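All runs were computed for an exercise; noise was put on by code.

Whatever the flask does, the monomer fed so far is shared among free monomer, monomer in chains and quenched substrate. On Wednesday's run at 2.00 h, with the feed over, that balance leaves 19.5% of the charge as quenched substrate, beside the 20.0% that its charge of protic impurity can take.

| flask | free monomer | transfer agent | protic impurity | initiator | remark | time |
|---|---|---|---|---|---|---|
| Tuesday's | 0.16 M (fed, over 2.0 h) | 0.024 M | 0.032 M | 2.4 mM | run made earlier; the fed solution adds 0.10 times the starting volume |  |
| Wednesday's | 0.16 M (fed, over 2.0 h) | 0.096 M | 0.032 M | 2.4 mM | run made earlier; the fed solution adds 0.10 times the starting volume |  |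
| Saturday's | 0.16 M (fed, over 2.0 h) | 0.048 M | 0.064 M | 2.4 mM | run made earlier; the fed solution adds 0.10 times the starting volume |  |
| flask | 0.16 M (fed, over 2.0 h) | 0.0480 M | 0.0320 M | 2.4 mM | the fed solution adds 0.10 times the starting volume | 4.0 h |

| run | time / h | monomer in chains / % | free monomer / % |
|---|---|---|---|
| Tuesday's | 0.667 | 0 | 14.4 |
| Tuesday's | 1.50 | 9.9 | 45.1 |
| Tuesday's | 3.00 | 47.0 | 33.3 |
| Tuesday's | 5.00 | 66.2 | 13.5 |
| Wednesday's | 0.417 | 0.2 | 8.1 |
| Wednesday's | 0.833 | 1.0 | 21.4 |
| Wednesday's | 2.00 | 18.8 | 61.7 |
| Wednesday's | 5.00 | 45.3 | 35.2 |
| Saturday's | 0.417 | 0.7 | 4.0 |
| Saturday's | 0.833 | 0.3 | 8.4 |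
| Saturday's | 2.00 | 10.6 | 49.1 |
| Saturday's | 5.00 | 41.4 | 18.0 |

(readings scatter by 0.3 percentage points)

- charges are per starting volume, the dose included; the dosed solution carries all of it
- the average divides the monomer in chains by the number of chains begun, living and dead together
- reactions considered so far: free monomer + initiator -> living end + monomer in chains; protic impurity + free monomer -> quenched substrate; free monomer + living end -> monomer in chains + living end; initiator -> spent initiator; living end + transfer agent -> dead chain
- the earlier runs do not show the number of chains; that part of a forecast is a guess
- percentages count the whole charge, also what has not yet gone in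

1. whether the average number of monomer units in a chain (chains begun, living or dead) reaches 40 by 4.0 h (yes / no)
2. average number of monomer units in a chain (chains begun, living or dead) at 4.0 h

What sets the pace in this flask after the feed? I count half-lives of free monomer, treating its loss as pseudo-first-order between late readings, which gives a reading of 0.451 /h on Tuesday's run and 0.187 /h on Wednesday's.

And for this flask? Taking the logarithm of that rate as linear in transfer agent up to the flask's 0.0480 M gives my estimate of the half-life of free monomer after the feed, 2.06 h.

What does that leave at 4.0 h? The flask has 0.971 half-lives after the feed, and if I start from Wednesday's 61.7% of free monomer, 31.5% of the charge stays free, which puts 48.5% in chains.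

But no run counts chains, so what is that worth for length? The flask charges 66.7 monomer units per initiator, so if every initiator began a chain the length would be 32.4, and reaching 40 requires that at most 80.9% of the initiator begins chains, a share that my reckoning cannot read.

The forecast does commit: yes, with a length of 50 between 39 and 72, and it adds: “The chain count is unobserved, so this is uncertain.”

The flask gives yes, with a length of 52.9, inside the forecast's range.

    free monomer + initiator → living end + monomer in chains (k = 0.390 /M/min)
    protic impurity + free monomer → quenched substrate (k = 5.30 /M/min)
    free monomer + living end → monomer in chains + living end, rate k3*[living end]*[free monomer] (k = 7.90 /M/min)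
    initiator → spent initiator (k = 0.00530 /min)
    living end + transfer agent → dead chain (kL = 0.120 /M/min)

From 58.4% at 2.00 h to 26.8% at 4.00 h, the flask's free monomer shows an average half-life of 1.78 h, shorter than the 2.06 h carried, while Saturday's run, with the flask's transfer agent but twice its protic impurity, reads 2.07 h from its last two readings. The flask's living end has a half-life by transfer of 2.2 h at 2.21 h, longer than the free monomer's average 1.78 h, and at 40.0 h the living end stands at 1.09 × 10⁻⁸ M with free monomer still at 10.3%.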